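**Retrosynthetic overview**
- The target comes from a C2-symmetric bis(3-aroyl-3-hydroxy-γ-butyrolactone) by one hydrogenolysis (two ArC=O to CH2, two OBn to OH).
- Key disconnection (twice): the bond between lactone C3 and the outer benzylic carbon. It is made by adding the carbene-bound acyl anion equivalent of O-benzylvanillin to the C3 ketone carbon of an α-keto lactone that racemises through its enol. This one step sets all four stereocentres.
- The bis(3-hydroxybutenolide) comes from a bis(2-oxo-4-arylbutanoic acid) and formaldehyde (aldol, lactonisation), which comes from divanillin and pyruvic acid (aldol condensation, C=C hydrogenation).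
- Divanillin comes from vanillin by oxidative 5,5'-phenol coupling.
- Ring order: biaryl bond first, then both lactone rings together (two-directional); no ring is formed after the key step.

Assumption: the sense of induction of the aminoindanol-derived triazolium salt in step 5 is assigned by analogy; if a mono-lactone model shows the opposite sense, the (5aR,10bS) salt is used with no other change.

**Step 1**
Reactants: 1 vanillin (4-hydroxy-3-methoxybenzaldehyde), two molecules
Product: 2 divanillin (6,6'-dihydroxy-5,5'-dimethoxy[1,1'-biphenyl]-3,3'-dicarbaldehyde)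
Conditions: Na2S2O8 (0.55 equiv), FeSO4·7H2O (2 mol%), H2O, 80 °C
Reagents that add atoms: none
Why: Oxidative phenol coupling: the phenoxyl radicals can only join C–C at C5, the one free ortho position (para and the other ortho position are blocked), and no stereocentre is formed.

**Step 2**
Reactants: 2 divanillin; 3 pyruvic acid (2.5 equiv)
Product: 4 (3E,3'E)-4,4'-(6,6'-dihydroxy-5,5'-dimethoxy[1,1'-biphenyl]-3,3'-diyl)bis(2-oxobut-3-enoic acid)
Conditions: KOH (7 equiv), MeOH–H2O, 0 → 25 °C; then aq. HCl to pH 1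
Reagents that add atoms: pyruvic acid (3), CC(=O)C(=O)O
Why: Claisen–Schmidt (crossed aldol) condensation of the pyruvate enolate with the non-enolisable aryl aldehydes, with dehydration giving the conjugated E-enones; no stereocentre is formed.

**Step 3**
Reactants: 4 the bis(enone keto acid)
Product: 5 4,4'-(6,6'-dihydroxy-5,5'-dimethoxy[1,1'-biphenyl]-3,3'-diyl)bis(2-oxobutanoic acid)
Conditions: H2 (1 atm), 5% Pd/C, THF–MeOH, 25 °C, stopped after 2 equiv H2
Reagents that add atoms: none
Why: Chemoselective heterogeneous hydrogenation: the aryl-conjugated C=C is reduced much faster over Pd than the α-keto acid carbonyl; no stereocentre is formed.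

**Step 4**
Reactants: 5 the bis(2-oxobutanoic acid); 6 formaldehyde
Product: 8 4,4'-[(6,6'-dihydroxy-5,5'-dimethoxy[1,1'-biphenyl]-3,3'-diyl)bis(methylene)]bis[3-hydroxyfuran-2(5H)-one], via bis(hydroxymethyl) keto acid 7 (not isolated)
Conditions: 37% aq. HCHO (2.1 equiv), K2CO3, H2O, 25 °C; then 6 M HCl, 60 °C
Reagents that add atoms: formaldehyde (6), C=O
Why: Aldol hydroxymethylation at the only enolisable carbon of each α-keto acid (a second addition is held back by using 1.05 equiv of HCHO per keto acid), then acid-catalysed γ-lactonisation, the same aldol–lactonisation that turns 2-oxobutanoic acid and acetaldehyde into 3-hydroxy-4,5-dimethylfuran-2(5H)-one; the lactone is obtained in its stable conjugated enol form, in which C4 is sp2, so no stereocontrol is needed here.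

**Step 5**
Reactants: 8 the bis(3-hydroxybutenolide); 9 4-(benzyloxy)-3-methoxybenzaldehyde (3 equiv)
Product: 11 (3S,3'S,4R,4'R)-4,4'-[(6,6'-dihydroxy-5,5'-dimethoxy[1,1'-biphenyl]-3,3'-diyl)bis(methylene)]bis{3-[4-(benzyloxy)-3-methoxybenzoyl]-3-hydroxydihydrofuran-2(3H)-one}, via bis(keto lactone) tautomer 10 (not isolated)
Conditions: (5aS,10bR)-2-(pentafluorophenyl)-5a,10b-dihydro-4H,6H-indeno[2,1-b][1,2,4]triazolo[4,3-d][1,4]oxazin-2-ium tetrafluoroborate (20 mol%), iPr2NEt (40 mol%), 4 Å molecular sieves, THF–CH2Cl2, 0 → 25 °C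
Reagents that add atoms: 4-(benzyloxy)-3-methoxybenzaldehyde (9), COc1cc(C=O)ccc1OCc1ccccc1
Why: Proposed new method: the chiral triazolylidene turns aldehyde 9 into a nucleophilic acyl anion equivalent (carbene-bound enaminol) that adds to the strongly electrophilic C3 ketone of keto tautomer 10, which forms from enol 8 under the amine base and racemises at C4 through that achiral enol; the ring forces attack anti to the C4 arylmethyl group (aroyl trans, OH cis to it) and the catalyst accepts only the (4R)-ketone, so both stereocentres of each lactone are set in one dynamic kinetic asymmetric cross-benzoin addition, the closest known reaction type being carbene-catalysed dynamic kinetic cross-benzoin additions of aldehydes to racemising β-stereogenic α-keto esters.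

**Step 6**
Reactants: 11 the bis(3-aroyl-3-hydroxy lactone)
Product: 12 bis-5,5-nortrachelogenin, (3R,3'R,4R,4'R)-4,4'-[(6,6'-dihydroxy-5,5'-dimethoxy[1,1'-biphenyl]-3,3'-diyl)bis(methylene)]bis[3-hydroxy-3-(4-hydroxy-3-methoxybenzyl)dihydrofuran-2(3H)-one]
Conditions: H2 (4 atm), 20% Pd(OH)2/C, AcOH–EtOAc, 45 °C
Reagents that add atoms: none
Why: Hydrogenolysis: the benzyl ethers are cleaved and each p-hydroxyaryl ketone is reduced through its benzylic alcohol to CH2, while C3 (quaternary) and C4 (no longer adjacent to an acidifying group) keep their configuration (the C3 descriptor changes from S to R only because the priorities change).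

**Compound list**
1 | vanillin (4-hydroxy-3-methoxybenzaldehyde) | COc1cc(C=O)ccc1O | starting material
2 | divanillin (6,6'-dihydroxy-5,5'-dimethoxy[1,1'-biphenyl]-3,3'-dicarbaldehyde) | COc1cc(C=O)cc(c1O)-c1cc(C=O)cc(OC)c1O | intermediate
3 | pyruvic acid | CC(=O)C(=O)O | starting material
4 | (3E,3'E)-4,4'-(6,6'-dihydroxy-5,5'-dimethoxy[1,1'-biphenyl]-3,3'-diyl)bis(2-oxobut-3-enoic acid) | COc1cc(/C=C/C(=O)C(=O)O)cc(c1O)-c1cc(/C=C/C(=O)C(=O)O)cc(OC)c1O | intermediate
5 | 4,4'-(6,6'-dihydroxy-5,5'-dimethoxy[1,1'-biphenyl]-3,3'-diyl)bis(2-oxobutanoic acid) | COc1cc(CCC(=O)C(=O)O)cc(c1O)-c1cc(CCC(=O)C(=O)O)cc(OC)c1O | intermediate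
6 | formaldehyde | C=O | starting material
7 | 4,4'-(6,6'-dihydroxy-5,5'-dimethoxy[1,1'-biphenyl]-3,3'-diyl)bis[3-(hydroxymethyl)-2-oxobutanoic acid], stereoisomer mixture | COc1cc(CC(CO)C(=O)C(=O)O)cc(c1O)-c1cc(CC(CO)C(=O)C(=O)O)cc(OC)c1O | intermediate
8 | 4,4'-[(6,6'-dihydroxy-5,5'-dimethoxy[1,1'-biphenyl]-3,3'-diyl)bis(methylene)]bis[3-hydroxyfuran-2(5H)-one] | COc1cc(CC2=C(O)C(=O)OC2)cc(c1O)-c1cc(CC2=C(O)C(=O)OC2)cc(OC)c1O | intermediate
9 | 4-(benzyloxy)-3-methoxybenzaldehyde (O-benzylvanillin) | COc1cc(C=O)ccc1OCc1ccccc1 | starting material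
10 | 4,4'-[(6,6'-dihydroxy-5,5'-dimethoxy[1,1'-biphenyl]-3,3'-diyl)bis(methylene)]bis(dihydrofuran-2,3-dione), keto tautomer of 8, configurationally labile at C4 | COc1cc(CC2COC(=O)C2=O)cc(c1O)-c1cc(CC2COC(=O)C2=O)cc(OC)c1O | intermediate
11 | (3S,3'S,4R,4'R)-4,4'-[(6,6'-dihydroxy-5,5'-dimethoxy[1,1'-biphenyl]-3,3'-diyl)bis(methylene)]bis{3-[4-(benzyloxy)-3-methoxybenzoyl]-3-hydroxydihydrofuran-2(3H)-one} | COc1cc(C(=O)[C@]2(O)C(=O)OC[C@H]2Cc2cc(OC)c(O)c(-c3cc(C[C@@H]4COC(=O)[C@@]4(O)C(=O)c4ccc(OCc5ccccc5)c(OC)c4)cc(OC)c3O)c2)ccc1OCc1ccccc1 | intermediate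
12 | bis-5,5-nortrachelogenin, (3R,3'R,4R,4'R) | COc1cc(C[C@]2(O)C(=O)OC[C@H]2Cc2cc(OC)c(O)c(-c3cc(C[C@@H]4COC(=O)[C@@]4(O)Cc4ccc(O)c(OC)c4)cc(OC)c3O)c2)ccc1O | target

**Totals**
Total step count: 6. Longest linear sequence: 6 (1 → 2 → 4 → 5 → 8 → 11 → 12).

**Three steps most likely to fail**

Step 5 (most likely). The ketone is present only as a minor tautomer of the enol, four acidic OH groups buffer the carbene, and both lactones must react with high selectivity. At 95:5 per lactone about 90% of the material is the C2-symmetric isomer and the meso-type diastereomer must be separated. The fallback sets out from 8 and comes back at 12, giving up the acyl anion addition. Dynamic kinetic asymmetric transfer hydrogenation of the keto tautomer 10 (RuCl(p-cymene)[(S,S)-TsDPEN] or its (R,R) antipode, whichever gives the 4R series, HCO2H–Et3N, DMF, 40 °C; hydride anti to the arylmethyl group) gives (3R,3'R,4R,4'R)-4,4'-[(6,6'-dihydroxy-5,5'-dimethoxy[1,1'-biphenyl]-3,3'-diyl)bis(methylene)]bis[3-hydroxydihydrofuran-2(3H)-one] F1. Benzylation of the two phenols (BnBr, K2CO3, DMF) gives its 6,6'-bis(benzyloxy) ether F2. Deprotonation of each lactone to the alkoxide enolate (LiN(iPr)2, 4.4 equiv, THF–DMPU, −78 °C) and C3-alkylation anti to the C4 substituent with 4-(benzyloxy)-3-methoxybenzyl bromide F3 (made from the commercial benzyl alcohol with PBr3) gives tetra-O-benzyl bis-5,5-nortrachelogenin F4. Hydrogenolysis (H2, Pd/C, EtOAc–EtOH) then gives 12.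

Step 4. A second hydroxymethylation at C3, base-induced dehydration of the aldol adduct, or incomplete lactonisation would lower the yield of 8. The fallback sets out from 2 and comes back at 8, building the lactone first and attaching it by condensation. Ethyl 4-hydroxy-5-oxo-2,5-dihydrofuran-3-carboxylate F5 (from diethyl oxalacetate sodium salt and aqueous formaldehyde) is hydrolysed and decarboxylated in hot dilute H2SO4 to 3-hydroxyfuran-2(5H)-one F6. Its nucleophilic C4 condenses with both aldehyde groups of 2 (piperidinium acetate, AcOH, 80 °C) to give (4E,4'E)-4,4'-[(6,6'-dihydroxy-5,5'-dimethoxy[1,1'-biphenyl]-3,3'-diyl)dimethanylylidene]bis(dihydrofuran-2,3-dione) F7. Hydrogenation of the exocyclic alkenes (H2, Pd/C, THF) gives 8.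

Step 6. The hindered ketone next to the quaternary carbinol may stop at the benzylic alcohol or rearrange under forcing acid. The fallback sets out from 11 and comes back at 12, separating deoxygenation from debenzylation. Ionic hydrogenation (Et3SiH, CF3CO2H, CH2Cl2, 0 °C) reduces both aryl ketones to CH2 through the alkoxy-stabilised benzylic cation and keeps the benzyl ethers, giving (3R,3'R,4R,4'R)-4,4'-[(6,6'-dihydroxy-5,5'-dimethoxy[1,1'-biphenyl]-3,3'-diyl)bis(methylene)]bis{3-[4-(benzyloxy)-3-methoxybenzyl]-3-hydroxydihydrofuran-2(3H)-one} F8. Neutral hydrogenolysis (H2, Pd/C, EtOAc) then gives 12.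

**Further compounds**
F1 | step 5 | (3R,3'R,4R,4'R)-4,4'-[(6,6'-dihydroxy-5,5'-dimethoxy[1,1'-biphenyl]-3,3'-diyl)bis(methylene)]bis[3-hydroxydihydrofuran-2(3H)-one] | COc1cc(C[C@@H]2COC(=O)[C@@H]2O)cc(c1O)-c1cc(C[C@@H]2COC(=O)[C@@H]2O)cc(OC)c1O
F2 | step 5 | (3R,3'R,4R,4'R)-4,4'-{[6,6'-bis(benzyloxy)-5,5'-dimethoxy[1,1'-biphenyl]-3,3'-diyl]bis(methylene)}bis[3-hydroxydihydrofuran-2(3H)-one] | COc1cc(C[C@@H]2COC(=O)[C@@H]2O)cc(c1OCc1ccccc1)-c1cc(C[C@@H]2COC(=O)[C@@H]2O)cc(OC)c1OCc1ccccc1
F3 | step 5 | 4-(benzyloxy)-3-methoxybenzyl bromide | COc1cc(CBr)ccc1OCc1ccccc1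
F4 | step 5 | (3R,3'R,4R,4'R)-4,4'-{[6,6'-bis(benzyloxy)-5,5'-dimethoxy[1,1'-biphenyl]-3,3'-diyl]bis(methylene)}bis{3-[4-(benzyloxy)-3-methoxybenzyl]-3-hydroxydihydrofuran-2(3H)-one} | COc1cc(C[C@]2(O)C(=O)OC[C@H]2Cc2cc(OC)c(OCc3ccccc3)c(-c3cc(C[C@@H]4COC(=O)[C@@]4(O)Cc4ccc(OCc5ccccc5)c(OC)c4)cc(OC)c3OCc3ccccc3)c2)ccc1OCc1ccccc1
F5 | step 4 | ethyl 4-hydroxy-5-oxo-2,5-dihydrofuran-3-carboxylate | CCOC(=O)C1=C(O)C(=O)OC1
F6 | step 4 | 3-hydroxyfuran-2(5H)-one | OC1=CCOC1=O
F7 | step 4 | (4E,4'E)-4,4'-[(6,6'-dihydroxy-5,5'-dimethoxy[1,1'-biphenyl]-3,3'-diyl)dimethanylylidene]bis(dihydrofuran-2,3-dione) | COc1cc(/C=C2\COC(=O)C2=O)cc(c1O)-c1cc(/C=C2\COC(=O)C2=O)cc(OC)c1O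
F8 | step 6 | (3R,3'R,4R,4'R)-4,4'-[(6,6'-dihydroxy-5,5'-dimethoxy[1,1'-biphenyl]-3,3'-diyl)bis(methylene)]bis{3-[4-(benzyloxy)-3-methoxybenzyl]-3-hydroxydihydrofuran-2(3H)-one} | COc1cc(C[C@]2(O)C(=O)OC[C@H]2Cc2cc(OC)c(O)c(-c3cc(C[C@@H]4COC(=O)[C@@]4(O)Cc4ccc(OCc5ccccc5)c(OC)c4)cc(OC)c3O)c2)ccc1OCc1ccccc1
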